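# Proposed total synthesis of CNP0177576.0 (depside 22) by carboxylate-directed C–H acylmethylation

## Analysis of the target

Target 22 is a depside: two separate benzene rings joined by an aryl ester between the C1 carboxyl carbon of ring A and the C4' oxygen of ring B. Ring A carries a hydroxyl at C2, a methoxy group at C4 and a 2-oxoheptyl chain at C6. Ring B carries the free acid at C1', a methoxy group at C2' and the same 2-oxoheptyl chain at C6'. There is no stereocentre and no double-bond geometry to control. The sensitive elements are the aryl ester, which base and nucleophiles cleave, and the two ortho pairs of a carboxyl carbon and a CH2–CO chain, each of which can fold to an isocoumarin when the carboxyl is activated or heated with acid. The difficulty is therefore differentiation, not the skeleton: ring A needs its C2 hydroxyl free and C4 methylated, ring B the reverse pattern with C4' acylated, and the hindered 2,6-disubstituted ring A acid must be coupled without its own ketone intercepting the activated carboxyl. The plan rests on one feature: in both rings the chain is ortho to the carboxyl carbon, and in a 2,4-dioxygenated benzoic acid C6–H is the only free ortho position. A carboxylate can therefore direct a metal to exactly that carbon, and the enol lactone that follows stores the keto acid in a neutral, inert form.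

## Retrosynthetic reasoning

Target 22 is traced back to its dibenzyl derivative 21, in which the ring A hydroxyl is a benzyl ether and the ring B acid a benzyl ester. The cut is placed at the two O–benzyl bonds so that the final operation is a neutral hydrogenolysis. The base-labile aryl ester and the ortho keto acid of ring B then never meet acid or base once the acid is free.

Diketone 21 comes from dioxolane 20 by unmasking the ring A ketone. The mask is removed while the ring B carboxyl is still an ester, so aqueous acid finds no free ortho keto acid. Ring B keeps its ketone free throughout, because its carboxyl is never activated.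

The central disconnection is the acyl C–O bond of the depside, which divides 20 into ring A acid 12 and ring B phenol 19. It is the only bond joining the halves, and it gives two pieces with the same carbon skeleton. The forward carbodiimide esterification must acylate a phenol with a 2,6-disubstituted benzoic acid. The dioxolane of 12 keeps the C6 ketone from attacking the activated carboxyl, and the C2 benzyl ether keeps the acid from acylating itself.

Acid 12 is reached from benzyl ester 11 by saponification, 11 from ketone 10 by ketalisation, and 10 from keto acid 9 by double benzylation. The ester is needed because a free ortho keto acid would lactonise under ketalisation. Base hydrolysis, not hydrogenolysis, frees the acid, so the C2 benzyl ether survives for the coupling.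

Keto acid 9 is the ring-opened form of hydroxy isocoumarin 8, and 8 comes from dimethoxy isocoumarin 7 by loss of the C8 methyl group. The two ethers of 7 differ by position: the peri oxygen can chelate a Lewis acid together with the lactone carbonyl, the C6 oxygen cannot. A symmetrical, purchasable dimethyl ether can therefore serve as the ring A source.

Isocoumarin 7 is cut at the bond between the arene carbon and C4 (the future C6–CH2 bond of ring A) and at the lactone O–C3 bond, giving acid 5 and ylide 4. This removes the whole seven-carbon chain in one piece with the ketone at the correct oxidation level. A cut between CH2 and CO, or inside the pentyl chain, would need a pre-functionalised benzylic carbon. The forward reaction has to functionalise one aromatic C–H bond; the free carboxyl of 5 directs it and the C2 methoxy group blocks the only other ortho site.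

Ylide 4 is cut at the bond between its carbonyl carbon and the ylide carbon, giving acyl chloride 2 and methylide 3, the latter made in the flask from salt 1.

Phenol 19 is the benzyl ester of hydroxy acid 18. Acid 18 comes from benzyl ether 16 by hydrogenolysis, and 16 from isocoumarin 17 by lactone opening. The C4' oxygen travels through the metal-catalysed step as an inert ether; the benzyl group is then moved from that oxygen to the carboxyl, leaving free exactly the hydroxyl that is to be acylated.

Isocoumarin 17 is cut in the same way as 7, giving acid 15 and the same ylide 4. Acid 15 comes from ester 13 by benzylation and saponification through 14. The same key reaction thus builds both rings, which is the reason for the convergent cut at the depside bond.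

## Alternatives that were turned down

Alternative 1: Ring A would be built from an open chain after the depside ester is already in place. The cuts are the acyl C–O bond and the C1–C6 bond of ring A. Thermolysis of dioxinone A2 would release an acylketene, the C4' hydroxyl of phenol A3 would capture it as triketo aryl ester A4, and an amine base would fold A4 by aldol condensation and dehydration to depside A1.
- For it: the ester forms from an unhindered acylketene, so no 2,6-disubstituted benzoic acid has to be coupled. On this point it is stronger than the chosen route.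
- Against it: A1 has a 2,4-dihydroxy ring A, so a selective C4 methylation is still needed on a base-labile depside. In A4 the aryloxide is a good leaving group, so closure to a 4-hydroxypyranone with loss of A3 competes with the aldol. A2 needs several chain-extension steps on sensitive polycarbonyl compounds. A3 still has to be made by separate arene chemistry, and both ketones would be unmasked by acid at the end.
- Comparison: the chosen route gives up the mild ester formation, but it starts from a bought arene with the C4 methyl ether in place and uses one reaction for both rings.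

Alternative 2: Ring B would be made by cycloaddition, forming the C1'–C2' and C5'–C6' bonds. Diene A6 would add to alkynoate A7, and loss of methanol and of the silyl group would aromatise the adduct to phenol A5.
- For it: the polarised partners fix the regiochemistry, and A5 emerges with the C4' hydroxyl free, C2' methylated and the acid already a benzyl ester. This is cleaner than the protecting-group relay of steps 8 to 12 here.
- Against it: the side chain is at the alcohol oxidation level. Since a free alcohol ortho to the ester would lactonise, desilylation and oxidation would have to follow the coupling, on the depside. A7 is a β-alkyl alkynoate and a sluggish dienophile, while A6 is thermally and hydrolytically fragile. Ring A is not addressed.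
- Comparison: the chosen route needs more protecting-group steps on ring B, but it delivers the ketone directly and makes ring A by the same step.

Alternative 3: Ring B would be made by aryne insertion, forming the C6'–CH2 and C1'–carboxyl bonds together. Fluoride would release an aryne from silyl triflate A9, and the aryne would insert into a C–C bond of malonate A10 to give homophthalate A8.
- For it: the methoxy group next to the aryne steers the nucleophile to the distal carbon, so site control is as good as in the chosen route, and the C4' oxygen is already differentiated as a 4-methoxybenzyl ether.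
- Against it: A9 needs a multistep preparation from a differentially protected resorcinol. A8 contains only two of the seven chain carbons, so the pentyl ketone must be added later by distinguishing two benzyl esters. Ring A again needs its own solution.
- Comparison: the chosen route has no such built-in oxygen differentiation, but it installs the complete chain in the key step and has fewer bond-forming steps after it.

Key step: step 2

Remark: methyl 4-hydroxy-2-methoxybenzoate 13 is assumed to be purchasable; the target is achiral, so no stereochemical assignment is needed.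

## Route

Step 1
Reactants: 1 trimethylsulfoxonium iodide; 2 hexanoyl chloride
Product: 4 dimethylsulfoxonium 2-oxoheptylide, via dimethylsulfoxonium methylide 3 (not isolated)
Conditions: KOtBu, THF, reflux; then 2 (0.4 equiv), 0 °C to rt
Reagents that add atoms: none
Why: Deprotonation of 1 gives methylide 3, which is C-acylated by 2; a second equivalent of 3 removes the more acidic α-proton of the acylated salt, so an excess of ylide is used. This is the standard acylation of dimethylsulfoxonium methylide to a β-keto sulfoxonium ylide.

Step 2
Reactants: 5 2,4-dimethoxybenzoic acid; 4 dimethylsulfoxonium 2-oxoheptylide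
Product: 7 6,8-dimethoxy-3-pentyl-1H-isochromen-1-one, via 2,4-dimethoxy-6-(2-oxoheptyl)benzoic acid 6 (not isolated)
Conditions: [Ru(p-cymene)Cl2]2 (5 mol%), NaOAc (1 equiv), CF3CH2OH, 80 °C, N2
Reagents that add atoms: none
Why: This is the carboxylate-directed C–H acylmethylation and annulation of benzoic acids with sulfoxonium ylides under divalent ruthenium catalysis, a known reaction type that gives 3-substituted isocoumarins. Acetate exchange on [Ru(p-cymene)Cl2]2 gives a ruthenium carboxylate of 5, and concerted metalation–deprotonation at C6–H forms a five-membered ruthenacycle. Ylide 4 binds through carbon and loses dimethyl sulfoxide to give a ruthenium carbene; migratory insertion of the aryl group and protodemetalation then create the C6–CH2 bond of keto acid 6. The carboxyl oxygen adds to the ketone carbonyl in a 6-exo-trig closure and the lactol loses water, so the one new ring is the enol lactone of 7. No stereocentre is formed. The step needs site selectivity, and the substrate secures it: the C2 methoxy group occupies the other ortho position, so the carboxylate can deliver the metal only to C6–H, while C3–H and C5–H cannot be reached through a five-membered metallacycle. Double functionalisation is excluded for the same reason, since no ortho C–H remains after one insertion.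

Step 3
Reactants: 7 6,8-dimethoxy-3-pentyl-1H-isochromen-1-one
Product: 8 8-hydroxy-6-methoxy-3-pentyl-1H-isochromen-1-one
Conditions: BCl3 (1.5 equiv), CH2Cl2, −78 to 0 °C; aq. NaHCO3
Reagents that add atoms: none
Why: BCl3 binds the lactone carbonyl and the peri C8 oxygen in a six-membered chelate, and chloride removes that methyl group by SN2 attack; the C6 methoxy group cannot chelate and should be retained at low temperature. Chelation-controlled mono-demethylation next to a carbonyl is standard for 8-methoxyisocoumarins.

Step 4
Reactants: 8 8-hydroxy-6-methoxy-3-pentyl-1H-isochromen-1-one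
Product: 9 2-hydroxy-4-methoxy-6-(2-oxoheptyl)benzoic acid
Conditions: KOH (2 M aq.), EtOH, 70 °C; then 1 M HCl, 0 °C, to pH 2–3
Reagents that add atoms: potassium hydroxide (aqueous), [K+].[OH-]
Why: Hydroxide adds to the lactone carbonyl and the enolate leaving group tautomerises to the ketone, which makes the opening irreversible in base; cold acidification releases 9 before it can re-close. Alkaline hydrolysis of isocoumarins to 2-(2-oxoalkyl)benzoic acids is classical.

Step 5
Reactants: 9 2-hydroxy-4-methoxy-6-(2-oxoheptyl)benzoic acid
Product: 10 benzyl 2-(benzyloxy)-4-methoxy-6-(2-oxoheptyl)benzoate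
Conditions: BnBr (2.4 equiv), K2CO3, DMF, rt to 45 °C
Reagents that add atoms: benzyl bromide, BrCc1ccccc1
Why: Williamson-type O-alkylation: the carboxylate reacts first and the hydrogen-bonded C2 phenoxide second on mild warming. K2CO3 is too weak to enolise the benzylic ketone appreciably, so C-alkylation should stay minor.

Step 6
Reactants: 10 benzyl 2-(benzyloxy)-4-methoxy-6-(2-oxoheptyl)benzoate
Product: 11 benzyl 2-(benzyloxy)-4-methoxy-6-[(2-pentyl-1,3-dioxolan-2-yl)methyl]benzoate
Conditions: (TMSOCH2)2 (3 equiv), TMSOTf (0.1 equiv), CH2Cl2, −78 to −20 °C; pyridine quench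
Reagents that add atoms: 1,2-bis(trimethylsilyloxy)ethane, C[Si](C)(C)OCCO[Si](C)(C)C
Why: Silyl-transfer ketalisation (Noyori conditions) runs at low temperature without free protic acid and is driven by formation of hexamethyldisiloxane. It is preferred to hot acid with the free diol, under which the ketone oxygen could displace the ortho benzyl ester and return an isocoumarin.

Step 7
Reactants: 11 benzyl 2-(benzyloxy)-4-methoxy-6-[(2-pentyl-1,3-dioxolan-2-yl)methyl]benzoate
Product: 12 2-(benzyloxy)-4-methoxy-6-[(2-pentyl-1,3-dioxolan-2-yl)methyl]benzoic acid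
Conditions: KOH (5 equiv), DMSO/H2O 4:1, 90 °C; then cold aq. KHSO4 to pH 4–5
Reagents that add atoms: potassium hydroxide (aqueous), [K+].[OH-]
Why: Saponification of a hindered benzyl benzoate by poorly solvated hydroxide in aqueous DMSO, which attacks even 2,6-disubstituted esters; the ketal and the benzyl ether are inert to base. Buffered cold acidification keeps the ketal intact next to the new acid.

Step 8
Reactants: 13 methyl 4-hydroxy-2-methoxybenzoate
Product: 15 4-(benzyloxy)-2-methoxybenzoic acid, via methyl 4-(benzyloxy)-2-methoxybenzoate 14 (not isolated)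
Conditions: BnBr (1.1 equiv), K2CO3, DMF, 60 °C; then NaOH (2 M aq.), MeOH, 60 °C; HCl
Reagents that add atoms: benzyl bromide, BrCc1ccccc1; sodium hydroxide (aqueous), [Na+].[OH-]
Why: Williamson benzylation of the phenol and ester saponification in the same flask, both routine. The benzyl ether is chosen because it behaves like the methoxy group of 5 in the C–H step and can later be removed without acid or base.

Step 9
Reactants: 15 4-(benzyloxy)-2-methoxybenzoic acid; 4 dimethylsulfoxonium 2-oxoheptylide
Product: 17 6-(benzyloxy)-8-methoxy-3-pentyl-1H-isochromen-1-one, via 4-(benzyloxy)-2-methoxy-6-(2-oxoheptyl)benzoic acid 16 (not isolated)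
Conditions: [Ru(p-cymene)Cl2]2 (5 mol%), NaOAc (1 equiv), CF3CH2OH, 80 °C, N2
Reagents that add atoms: none
Why: The same carboxylate-directed C–H acylmethylation and 6-exo-trig lactonisation as in step 2. The C2 methoxy group again leaves C6–H as the only ortho position, and the benzyl ether is a spectator.

Step 10
Reactants: 17 6-(benzyloxy)-8-methoxy-3-pentyl-1H-isochromen-1-one
Product: 16 4-(benzyloxy)-2-methoxy-6-(2-oxoheptyl)benzoic acid
Conditions: KOH (2 M aq.), EtOH, 70 °C; then 1 M HCl, 0 °C
Reagents that add atoms: potassium hydroxide (aqueous), [K+].[OH-]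
Why: Alkaline opening of the enol lactone as in step 4; the aryl benzyl ether is stable to hydroxide. Acid 16 is the species that passed through step 9; isolating the neutral lactone 17 first allows unreacted 15 to be washed out with base.

Step 11
Reactants: 16 4-(benzyloxy)-2-methoxy-6-(2-oxoheptyl)benzoic acid
Product: 18 4-hydroxy-2-methoxy-6-(2-oxoheptyl)benzoic acid
Conditions: H2 (1 atm), Pd/C (10 wt% Pd metal on carbon), EtOAc, rt
Reagents that add atoms: none
Why: Catalytic hydrogenolysis of an aryl benzyl ether. The ketone is neither benzylic nor conjugated and should not be reduced at one atmosphere in ethyl acetate.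

Step 12
Reactants: 18 4-hydroxy-2-methoxy-6-(2-oxoheptyl)benzoic acid
Product: 19 benzyl 4-hydroxy-2-methoxy-6-(2-oxoheptyl)benzoate
Conditions: BnBr (1.05 equiv), KHCO3 (1.1 equiv), DMF, rt
Reagents that add atoms: benzyl bromide, BrCc1ccccc1
Why: Chemoselective O-alkylation of a carboxylate: hydrogencarbonate deprotonates the carboxylic acid but not the phenol, so only the ester forms and the C4 hydroxyl stays free for the coupling.

Step 13
Reactants: 12 2-(benzyloxy)-4-methoxy-6-[(2-pentyl-1,3-dioxolan-2-yl)methyl]benzoic acid; 19 benzyl 4-hydroxy-2-methoxy-6-(2-oxoheptyl)benzoate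
Product: 20 benzyl 4-{[2-(benzyloxy)-4-methoxy-6-((2-pentyl-1,3-dioxolan-2-yl)methyl)benzoyl]oxy}-2-methoxy-6-(2-oxoheptyl)benzoate
Conditions: DCC (1.2 equiv), DMAP (0.2 equiv), CH2Cl2, 0 °C to rt
Reagents that add atoms: none
Why: Steglich esterification: DMAP intercepts the O-acylisourea of 12 as an acylpyridinium ion, which acylates the phenol of 19. The dioxolane stops the C6 ketone of 12 from attacking the activated carboxyl, and the benzyl ether removes the competing phenol. The free ketone of 19 is a spectator because its neighbouring carboxyl is an unactivated ester.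

Step 14
Reactants: 20 benzyl 4-{[2-(benzyloxy)-4-methoxy-6-((2-pentyl-1,3-dioxolan-2-yl)methyl)benzoyl]oxy}-2-methoxy-6-(2-oxoheptyl)benzoate
Product: 21 benzyl 4-{[2-(benzyloxy)-4-methoxy-6-(2-oxoheptyl)benzoyl]oxy}-2-methoxy-6-(2-oxoheptyl)benzoate
Conditions: 2 M HCl (aq.)/THF 1:5, rt
Reagents that add atoms: water, O
Why: Acid-catalysed hydrolysis of a dialkyl ketone dioxolane at room temperature. Benzyl ether, benzyl ester and aryl ester should tolerate dilute aqueous acid at this temperature, and with both carboxyl groups esterified there is no free keto acid that could lactonise.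

Step 15
Reactants: 21 benzyl 4-{[2-(benzyloxy)-4-methoxy-6-(2-oxoheptyl)benzoyl]oxy}-2-methoxy-6-(2-oxoheptyl)benzoate
Product: 22 4-{[2-hydroxy-4-methoxy-6-(2-oxoheptyl)benzoyl]oxy}-2-methoxy-6-(2-oxoheptyl)benzoic acid (CNP0177576.0)
Conditions: H2 (1 atm), Pd/C (10 wt% Pd metal on carbon), EtOAc, rt
Reagents that add atoms: none
Why: Hydrogenolysis cleaves the benzyl ether of ring A and the benzyl ester of ring B in one neutral operation, with toluene as the only co-product. The aryl ester, both ketones and both methoxy groups are untouched, so the sensitive keto acid is liberated last and meets no acid or base.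

## Compound list

1 | trimethylsulfoxonium iodide | C[S+](C)(C)=O.[I-] | starting material
2 | hexanoyl chloride | CCCCCC(=O)Cl | starting material
3 | dimethylsulfoxonium methylide | C=S(C)(C)=O | intermediate
4 | dimethylsulfoxonium 2-oxoheptylide | CCCCCC(=O)C=S(C)(C)=O | intermediate
5 | 2,4-dimethoxybenzoic acid | COc1ccc(C(=O)O)c(OC)c1 | starting material
6 | 2,4-dimethoxy-6-(2-oxoheptyl)benzoic acid | CCCCCC(=O)Cc1cc(OC)cc(OC)c1C(=O)O | intermediate
7 | 6,8-dimethoxy-3-pentyl-1H-isochromen-1-one | CCCCCC1=Cc2cc(OC)cc(OC)c2C(=O)O1 | intermediate
8 | 8-hydroxy-6-methoxy-3-pentyl-1H-isochromen-1-one | CCCCCC1=Cc2cc(OC)cc(O)c2C(=O)O1 | intermediate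
9 | 2-hydroxy-4-methoxy-6-(2-oxoheptyl)benzoic acid | CCCCCC(=O)Cc1cc(OC)cc(O)c1C(=O)O | intermediate
10 | benzyl 2-(benzyloxy)-4-methoxy-6-(2-oxoheptyl)benzoate | CCCCCC(=O)Cc1cc(OC)cc(OCc2ccccc2)c1C(=O)OCc1ccccc1 | intermediate
11 | benzyl 2-(benzyloxy)-4-methoxy-6-[(2-pentyl-1,3-dioxolan-2-yl)methyl]benzoate | CCCCCC1(Cc2cc(OC)cc(OCc3ccccc3)c2C(=O)OCc2ccccc2)OCCO1 | intermediate
12 | 2-(benzyloxy)-4-methoxy-6-[(2-pentyl-1,3-dioxolan-2-yl)methyl]benzoic acid | CCCCCC1(Cc2cc(OC)cc(OCc3ccccc3)c2C(=O)O)OCCO1 | intermediate
13 | methyl 4-hydroxy-2-methoxybenzoate | COC(=O)c1ccc(O)cc1OC | starting material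
14 | methyl 4-(benzyloxy)-2-methoxybenzoate | COC(=O)c1ccc(OCc2ccccc2)cc1OC | intermediate
15 | 4-(benzyloxy)-2-methoxybenzoic acid | COc1cc(OCc2ccccc2)ccc1C(=O)O | intermediate
16 | 4-(benzyloxy)-2-methoxy-6-(2-oxoheptyl)benzoic acid | CCCCCC(=O)Cc1cc(OCc2ccccc2)cc(OC)c1C(=O)O | intermediate
17 | 6-(benzyloxy)-8-methoxy-3-pentyl-1H-isochromen-1-one | CCCCCC1=Cc2cc(OCc3ccccc3)cc(OC)c2C(=O)O1 | intermediate
18 | 4-hydroxy-2-methoxy-6-(2-oxoheptyl)benzoic acid | CCCCCC(=O)Cc1cc(O)cc(OC)c1C(=O)O | intermediate
19 | benzyl 4-hydroxy-2-methoxy-6-(2-oxoheptyl)benzoate | CCCCCC(=O)Cc1cc(O)cc(OC)c1C(=O)OCc1ccccc1 | intermediate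
20 | benzyl 4-{[2-(benzyloxy)-4-methoxy-6-((2-pentyl-1,3-dioxolan-2-yl)methyl)benzoyl]oxy}-2-methoxy-6-(2-oxoheptyl)benzoate | CCCCCC(=O)Cc1cc(OC(=O)c2c(CC3(CCCCC)OCCO3)cc(OC)cc2OCc2ccccc2)cc(OC)c1C(=O)OCc1ccccc1 | intermediate
21 | benzyl 4-{[2-(benzyloxy)-4-methoxy-6-(2-oxoheptyl)benzoyl]oxy}-2-methoxy-6-(2-oxoheptyl)benzoate | CCCCCC(=O)Cc1cc(OC(=O)c2c(CC(=O)CCCCC)cc(OC)cc2OCc2ccccc2)cc(OC)c1C(=O)OCc1ccccc1 | intermediate
22 | 4-{[2-hydroxy-4-methoxy-6-(2-oxoheptyl)benzoyl]oxy}-2-methoxy-6-(2-oxoheptyl)benzoic acid (CNP0177576.0) | CCCCCC(=O)Cc1cc(OC)cc(O)c1C(=O)Oc1cc(CC(=O)CCCCC)c(C(=O)O)c(OC)c1 | target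

## Step count and least certain steps

Total step count: 15. Longest linear sequence: 10 steps (steps 1, 2, 3, 4, 5, 6, 7, 13, 14 and 15). The ring B branch (steps 8 to 12) joins at step 13.

**Step 2 (key step).** The most likely failure is stalled metalation. The C2 methoxy group twists the carboxylate and can bind ruthenium together with it in a chelate that does not lead to C–H cleavage, while the ylide is slowly protonated and lost. Arrest at keto acid 6 would be harmless, since a trace of acid closes it to 7. The fallback abandons C–H activation for lateral metalation: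
- It sets out from hexanoyl chloride 2, which is converted with N,O-dimethylhydroxylamine hydrochloride and triethylamine into N-methoxy-N-methylhexanamide F1.
- Purchased methyl 2,4-dimethoxy-6-methylbenzoate F2 is deprotonated at its benzylic methyl group with LiN(iPr)2 in THF at −78 °C and acylated with F1 to give methyl 2,4-dimethoxy-6-(2-oxoheptyl)benzoate F3.
- Heating F3 with catalytic p-toluenesulfonic acid in toluene closes it, with loss of methanol, and the route is rejoined at isocoumarin 7.

**Step 6.** The risk is that the activated ketone is captured by the neighbouring ester carbonyl oxygen instead of the silylated diol, so that the benzyl group is expelled and the material returns to an isocoumarin. The fallback changes the mask to a thioketal, which forms faster and irreversibly: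
- It sets out from ketone 10, which with ethane-1,2-dithiol and catalytic BF3·OEt2 in CH2Cl2 at 0 °C gives benzyl 2-(benzyloxy)-4-methoxy-6-[(2-pentyl-1,3-dithiolan-2-yl)methyl]benzoate F4.
- Saponification as in step 7 gives 2-(benzyloxy)-4-methoxy-6-[(2-pentyl-1,3-dithiolan-2-yl)methyl]benzoic acid F5.
- Coupling with 19 as in step 13 gives benzyl 4-{[2-(benzyloxy)-4-methoxy-6-((2-pentyl-1,3-dithiolan-2-yl)methyl)benzoyl]oxy}-2-methoxy-6-(2-oxoheptyl)benzoate F6.
- Alkylative hydrolysis of F6 with MeI and NaHCO3 in aqueous acetonitrile returns to the route at diketone 21, without any aqueous acid.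

**Step 9.** The risks are those of step 2, with one more: the benzyl ether makes the substrate less soluble and bulkier, so conversion may stop early. The fallback takes ring B from the ring A series:
- It sets out from isocoumarin 7, which with excess BBr3 in CH2Cl2 gives 6,8-dihydroxy-3-pentyl-1H-isochromen-1-one F7.
- One equivalent of benzyl bromide with K2CO3 in acetone alkylates only the non-chelated C6 hydroxyl to give 6-(benzyloxy)-8-hydroxy-3-pentyl-1H-isochromen-1-one F8.
- Methylation of the chelated C8 hydroxyl with MeI and K2CO3 in DMF at 50 °C rejoins the route at isocoumarin 17.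

**Step 13.** The likely failure is rearrangement of the hindered O-acylisourea to an unreactive N-acylurea before the weakly nucleophilic phenol or DMAP attacks. The fallback replaces in-flask activation by a small, isolable acyl donor. It sets out from acid 12, which with cyanuric fluoride and pyridine in CH2Cl2 gives 2-(benzyloxy)-4-methoxy-6-[(2-pentyl-1,3-dioxolan-2-yl)methyl]benzoyl fluoride F9. Treating F9 with phenol 19, N,N-diisopropylethylamine and DMAP returns to the route at depside 20.

**Step 14.** The risk is acid-triggered depside cleavage: once the ring A ketone is free, its enol can attack the aryl ester carbonyl and expel the ring B phenol, re-forming an isocoumarin. The fallback uses a ketal that is removed by hydrogenolysis, so no acid step follows the coupling: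
- It sets out from ketone 10, which with 1,2-bis[(trimethylsilyloxy)methyl]benzene and catalytic TMSOTf gives benzyl 2-(benzyloxy)-4-methoxy-6-[(3-pentyl-1,5-dihydro-2,4-benzodioxepin-3-yl)methyl]benzoate F10.
- Saponification gives 2-(benzyloxy)-4-methoxy-6-[(3-pentyl-1,5-dihydro-2,4-benzodioxepin-3-yl)methyl]benzoic acid F11.
- Coupling with 19 gives benzyl 4-{[2-(benzyloxy)-4-methoxy-6-((3-pentyl-1,5-dihydro-2,4-benzodioxepin-3-yl)methyl)benzoyl]oxy}-2-methoxy-6-(2-oxoheptyl)benzoate F12.
- Hydrogenolysis of F12 over Pd/C cleaves the benzylic ketal together with both benzyl groups and arrives directly at target 22.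

## Further compounds

F1 | step 2 | N-methoxy-N-methylhexanamide | CCCCCC(=O)N(C)OC
F2 | step 2 | methyl 2,4-dimethoxy-6-methylbenzoate | COC(=O)c1c(C)cc(OC)cc1OC
F3 | step 2 | methyl 2,4-dimethoxy-6-(2-oxoheptyl)benzoate | CCCCCC(=O)Cc1cc(OC)cc(OC)c1C(=O)OC
F4 | step 6 | benzyl 2-(benzyloxy)-4-methoxy-6-[(2-pentyl-1,3-dithiolan-2-yl)methyl]benzoate | CCCCCC1(Cc2cc(OC)cc(OCc3ccccc3)c2C(=O)OCc2ccccc2)SCCS1
F5 | step 6 | 2-(benzyloxy)-4-methoxy-6-[(2-pentyl-1,3-dithiolan-2-yl)methyl]benzoic acid | CCCCCC1(Cc2cc(OC)cc(OCc3ccccc3)c2C(=O)O)SCCS1
F6 | step 6 | benzyl 4-{[2-(benzyloxy)-4-methoxy-6-((2-pentyl-1,3-dithiolan-2-yl)methyl)benzoyl]oxy}-2-methoxy-6-(2-oxoheptyl)benzoate | CCCCCC(=O)Cc1cc(OC(=O)c2c(CC3(CCCCC)SCCS3)cc(OC)cc2OCc2ccccc2)cc(OC)c1C(=O)OCc1ccccc1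
F7 | step 9 | 6,8-dihydroxy-3-pentyl-1H-isochromen-1-one | CCCCCC1=Cc2cc(O)cc(O)c2C(=O)O1
F8 | step 9 | 6-(benzyloxy)-8-hydroxy-3-pentyl-1H-isochromen-1-one | CCCCCC1=Cc2cc(OCc3ccccc3)cc(O)c2C(=O)O1
F9 | step 13 | 2-(benzyloxy)-4-methoxy-6-[(2-pentyl-1,3-dioxolan-2-yl)methyl]benzoyl fluoride | CCCCCC1(Cc2cc(OC)cc(OCc3ccccc3)c2C(F)=O)OCCO1
F10 | step 14 | benzyl 2-(benzyloxy)-4-methoxy-6-[(3-pentyl-1,5-dihydro-2,4-benzodioxepin-3-yl)methyl]benzoate | CCCCCC1(Cc2cc(OC)cc(OCc3ccccc3)c2C(=O)OCc2ccccc2)OCc2ccccc2CO1
F11 | step 14 | 2-(benzyloxy)-4-methoxy-6-[(3-pentyl-1,5-dihydro-2,4-benzodioxepin-3-yl)methyl]benzoic acid | CCCCCC1(Cc2cc(OC)cc(OCc3ccccc3)c2C(=O)O)OCc2ccccc2CO1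
F12 | step 14 | benzyl 4-{[2-(benzyloxy)-4-methoxy-6-((3-pentyl-1,5-dihydro-2,4-benzodioxepin-3-yl)methyl)benzoyl]oxy}-2-methoxy-6-(2-oxoheptyl)benzoate | CCCCCC(=O)Cc1cc(OC(=O)c2c(CC3(CCCCC)OCc4ccccc4CO3)cc(OC)cc2OCc2ccccc2)cc(OC)c1C(=O)OCc1ccccc1
A1 | alternative 1 | benzyl 4-{[2,4-dihydroxy-6-((2-pentyl-1,3-dioxolan-2-yl)methyl)benzoyl]oxy}-2-methoxy-6-[(2-pentyl-1,3-dioxolan-2-yl)methyl]benzoate | CCCCCC1(Cc2cc(O)cc(O)c2C(=O)Oc2cc(CC3(CCCCC)OCCO3)c(C(=O)OCc3ccccc3)c(OC)c2)OCCO1
A2 | alternative 1 | 6-[2,4-dioxo-5-(2-pentyl-1,3-dioxolan-2-yl)pentyl]-2,2-dimethyl-4H-1,3-dioxin-4-one | CCCCCC1(CC(=O)CC(=O)CC2=CC(=O)OC(C)(C)O2)OCCO1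
A3 | alternative 1 | benzyl 4-hydroxy-2-methoxy-6-[(2-pentyl-1,3-dioxolan-2-yl)methyl]benzoate | CCCCCC1(Cc2cc(O)cc(OC)c2C(=O)OCc2ccccc2)OCCO1
A4 | alternative 1 | benzyl 2-methoxy-6-[(2-pentyl-1,3-dioxolan-2-yl)methyl]-4-{[3,5,7-trioxo-8-(2-pentyl-1,3-dioxolan-2-yl)octanoyl]oxy}benzoate | CCCCCC1(CC(=O)CC(=O)CC(=O)CC(=O)Oc2cc(CC3(CCCCC)OCCO3)c(C(=O)OCc3ccccc3)c(OC)c2)OCCO1
A5 | alternative 2 | benzyl 2-[2-(tert-butyldimethylsilyloxy)heptyl]-4-hydroxy-6-methoxybenzoate (racemic) | CCCCCC(Cc1cc(O)cc(OC)c1C(=O)OCc1ccccc1)O[Si](C)(C)C(C)(C)C
A6 | alternative 2 | 1,1-dimethoxy-3-(trimethylsilyloxy)buta-1,3-diene | COC(OC)=CC(=C)O[Si](C)(C)C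
A7 | alternative 2 | benzyl 5-(tert-butyldimethylsilyloxy)dec-2-ynoate (racemic) | CCCCCC(CC#CC(=O)OCc1ccccc1)O[Si](C)(C)C(C)(C)C
A8 | alternative 3 | benzyl 2-(2-benzyloxy-2-oxoethyl)-6-methoxy-4-(4-methoxybenzyloxy)benzoate | COc1ccc(COc2cc(OC)c(C(=O)OCc3ccccc3)c(CC(=O)OCc3ccccc3)c2)cc1
A9 | alternative 3 | 3-methoxy-5-(4-methoxybenzyloxy)-2-(trimethylsilyl)phenyl trifluoromethanesulfonate | COc1ccc(COc2cc(OC)c([Si](C)(C)C)c(OS(=O)(=O)C(F)(F)F)c2)cc1
A10 | alternative 3 | dibenzyl malonate | O=C(CC(=O)OCc1ccccc1)OCc1ccccc1
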